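**Retrosynthetic overview**
1. C6 prenyl: installed last by aromatic Claisen shift of a 2-methylbut-3-en-2-yl ether on O5; until then this ether caps O5, the only other oxygen ortho to the acyl-bearing carbon C4a.
2. Pyranone ring (O1–C2): quinine-catalysed 6-endo oxa-Michael addition of the O1 phenol to a tigloyl ketone on C4a, set off in the same flask by methanolysis of a temporary aryl lactone that is not in the target.
3. Enabling feature: O1 sits on C8a next to C8, and the ester carbon C1' of the C8 side chain is three bonds from C8, so O1 and C1' can be tied into a six-membered chroman-2-one ring (O1, C8a, C8, C3', C2', C1'); this ring hides O1 and stores the future methyl ester.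
4. Lactone precursor: Friedel–Crafts tigloylation next to the lactone oxygen of (4R)-5,7-dihydroxy-4-propylchroman-2-one; the benzylic centre C3' comes from copper-catalysed asymmetric 1,4-addition of n-PrMgBr to 5,7-dimethoxycoumarin.
5. Ring order: lactone ring (present in the starting coumarin) → pyranone ring, closed as the lactone ring is opened (key step); the benzene ring is bought.

Key step: step 7

Assumption: the facial sense of the copper–ferrocenyl diphosphine catalyst (step 1) and of quinine (step 7) is taken from the closest substrate classes; if either runs the other way here, the mirror-image ligand or the pseudo-enantiomeric alkaloid quinidine is used instead.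
Numbering: steps 1–6 use the chroman-2-one numbering of the lactone, steps 7–8 the chroman-4-one numbering of the target; lactone O1, C8, O7, C6, O5, C4a and C4 become target O1, C4a, O5, C6, O7, C8 and side-chain C3'.

Step 1
Reactants: 1 5,7-dimethoxycoumarin; 2 n-propylmagnesium bromide
Product: 3 (4R)-5,7-dimethoxy-4-propyl-3,4-dihydro-2H-chromen-2-one
Conditions: n-PrMgBr (1.5 equiv), CuBr·SMe2 (5 mol%), (R)-1-[(Sp)-2-(dicyclohexylphosphino)ferrocenyl]ethyldiphenylphosphine (6 mol%), CH2Cl2, −72 °C; then 1 M HCl
Reagents that add atoms: n-propylmagnesium bromide, CCC[Mg]Br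
Why: Copper-catalysed asymmetric conjugate addition of a Grignard reagent to the coumarin (a cyclic aryl enoate) should give the 4-alkylchroman-2-one, the chiral ferrocenyl diphosphine–copper complex delivering the propyl group to one enantioface of C4 and thereby setting the 4R centre, while the low temperature suppresses 1,2-addition to the lactone.

Step 2
Reactants: 3 (4R)-5,7-dimethoxy-4-propyl-3,4-dihydro-2H-chromen-2-one
Product: 4 (4R)-5,7-dihydroxy-4-propyl-3,4-dihydro-2H-chromen-2-one
Conditions: BBr3 (4 equiv), CH2Cl2, −78 °C → rt; H2O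
Reagents that add atoms: none
Why: Lewis-acid ether cleavage with BBr3 removes both aryl methyl groups, any acyl–oxygen opening of the lactone re-closing on acidic work-up, and the C4 centre is not acidic and stays untouched.

Step 3
Reactants: 4 (4R)-5,7-dihydroxy-4-propyl-3,4-dihydro-2H-chromen-2-one; 5 tigloyl chloride [(2E)-2-methylbut-2-enoyl chloride]
Product: 6 (4R)-5,7-dihydroxy-8-[(2E)-2-methylbut-2-enoyl]-4-propyl-3,4-dihydro-2H-chromen-2-one
Conditions: 5 (1.1 equiv), AlCl3 (4 equiv), PhNO2–CH2Cl2, 0 °C → rt; ice, 1 M HCl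
Reagents that add atoms: tigloyl chloride, C/C=C(\C)C(Cl)=O
Why: Friedel–Crafts acylation (directly or by O-acylation and Fries shift) of the phloroglucinol-type ring is expected at C8, between the 7-hydroxyl and the lactone oxygen, as with 5,7-dihydroxycoumarins, because C6 lies between two bulky aluminium phenoxides, and the enone should survive since its only neighbouring hydroxyl (O7) is held in a chelate and the other ortho oxygen is locked in the lactone.

Step 4
Reactants: 6 (4R)-5,7-dihydroxy-8-[(2E)-2-methylbut-2-enoyl]-4-propyl-3,4-dihydro-2H-chromen-2-one; 7 acetic anhydride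
Product: 8 (4R)-7-hydroxy-8-[(2E)-2-methylbut-2-enoyl]-2-oxo-4-propyl-3,4-dihydro-2H-chromen-5-yl acetate
Conditions: Ac2O (1.05 equiv), pyridine, CH2Cl2, 0 °C
Reagents that add atoms: acetic anhydride, CC(=O)OC(C)=O
Why: Chemoselective O-acetylation should take the 5-hydroxyl, which is para to the ketone, acidic and not chelated, and leave the 7-hydroxyl, which is hydrogen-bonded to the tigloyl carbonyl, while pyridine at 0 °C is too weak a base to start an oxa-Michael addition of O7.

Step 5
Reactants: 9 2-methylbut-3-en-2-ol; 10 di-tert-butyl dicarbonate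
Product: 11 tert-butyl 2-methylbut-3-en-2-yl carbonate
Conditions: n-BuLi (1.05 equiv), THF, 0 °C; then 10, 0 °C → rt
Reagents that add atoms: di-tert-butyl dicarbonate, CC(C)(C)OC(=O)OC(=O)OC(C)(C)C
Why: Acylation of the lithium alkoxide of the tertiary allylic alcohol with di-tert-butyl dicarbonate gives the mixed carbonate that serves as the 1,1-dimethylallyl donor, and no stereocentre is involved.

Step 6
Reactants: 8 (4R)-7-hydroxy-8-[(2E)-2-methylbut-2-enoyl]-2-oxo-4-propyl-3,4-dihydro-2H-chromen-5-yl acetate; 11 tert-butyl 2-methylbut-3-en-2-yl carbonate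
Product: 12 (4R)-8-[(2E)-2-methylbut-2-enoyl]-7-[(2-methylbut-3-en-2-yl)oxy]-2-oxo-4-propyl-3,4-dihydro-2H-chromen-5-yl acetate
Conditions: Pd(PPh3)4 (10 mol%), 11 (3 equiv), THF, 0 °C → rt
Reagents that add atoms: tert-butyl 2-methylbut-3-en-2-yl carbonate, CC(C)(C)OC(=O)OC(C)(C)C=C
Why: Tsuji–Trost O-allylation, in which zerovalent palladium ionises 11 with loss of CO2 to a 1,1-dimethylallyl–palladium cation and tert-butoxide, the latter deprotonates the chelated 7-hydroxyl, and the phenoxide is expected to attack the tertiary terminus at low temperature to give the branched ether faster than it can add to the neighbouring enone, since base is present only in catalytic, transient amount.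

Step 7
Reactants: 12 (4R)-8-[(2E)-2-methylbut-2-enoyl]-7-[(2-methylbut-3-en-2-yl)oxy]-2-oxo-4-propyl-3,4-dihydro-2H-chromen-5-yl acetate; 13 methanol
Product: 16 methyl (3R)-3-{(2R,3S)-7-hydroxy-2,3-dimethyl-5-[(2-methylbut-3-en-2-yl)oxy]-4-oxo-3,4-dihydro-2H-chromen-8-yl}hexanoate, via deacetylated lactone 14 (not isolated), via seco phenol ester 15 (not isolated)
Conditions: (−)-quinine (20 mol%), MeOH (20 equiv), PhCl, rt
Reagents that add atoms: methanol, CO
Why: Proposed new method: quinine is asked to act twice in one flask, first as a general base that lets methanol open the two aryl esters of 12 (the acetate on O7 and then the lactone, both with acyl-stabilised phenoxide leaving groups; closest known type: amine- and alkaloid-catalysed alcoholysis of activated esters and anhydrides), which turns the lactone carbonyl into the methyl ester of the target and sets the O1 phenol free beside the tigloyl ketone in 15, and then as the chiral base of the known quinine-catalysed intramolecular oxa-Michael addition of o-tigloylphenols. The pyranone ring closes by 6-endo-trig attack of O1 on the β-carbon of the enone, which forms the O1–C2 bond. C2 (R) is set by the alkaloid, whose protonated quinuclidine pairs with the phenoxide while its C9 hydroxyl binds the enone carbonyl and exposes one enantioface, and C3 (S) follows from kinetic protonation of the resulting enol on the face that leaves the two methyl groups cis, the isomer known to form under these non-equilibrating conditions. Regioselectivity between the two oxygens ortho to the ketone is secured because O5 is capped as the tertiary allyl ether and O1 appears only when the lactone ring opens, while O7 is para to the ketone and cannot reach the enone. The C3' centre of the side chain is five atoms from C2 and should remain a spectator, so the step is catalyst-controlled. The untested points are the rate of the alkaloid-mediated lactone methanolysis and the enantioselectivity in a medium that contains methanol.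

Step 8
Reactants: 16 methyl (3R)-3-{(2R,3S)-7-hydroxy-2,3-dimethyl-5-[(2-methylbut-3-en-2-yl)oxy]-4-oxo-3,4-dihydro-2H-chromen-8-yl}hexanoate
Product: 17 methyl (3R)-3-[(2R,3S)-5,7-dihydroxy-2,3-dimethyl-6-(3-methylbut-2-en-1-yl)-4-oxo-3,4-dihydro-2H-chromen-8-yl]hexanoate (target)
Conditions: Eu(fod)3 = tris(6,6,7,7,8,8,8-heptafluoro-2,2-dimethyl-3,5-octanedionato)europium (10 mol%), CHCl3, 60 °C
Reagents that add atoms: none
Why: Aromatic Claisen rearrangement, a [3,3] shift of the aryl 1,1-dimethylallyl ether accelerated by the europium Lewis acid held between O5 and the C4 carbonyl, should deliver the 3-methylbut-2-enyl group to C6, the only open ortho position (C4a is blocked and the para carbon C8 is substituted), and tautomerisation then gives the hydrogen-bonded 5-hydroxyl without touching any stereocentre.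

**Compound list**
1 | 5,7-dimethoxycoumarin (5,7-dimethoxy-2H-chromen-2-one) | COc1cc(OC)c2ccc(=O)oc2c1 | starting material
2 | n-propylmagnesium bromide | CCC[Mg]Br | starting material
3 | (4R)-5,7-dimethoxy-4-propyl-3,4-dihydro-2H-chromen-2-one | CCC[C@@H]1CC(=O)Oc2cc(OC)cc(OC)c12 | intermediate
4 | (4R)-5,7-dihydroxy-4-propyl-3,4-dihydro-2H-chromen-2-one | CCC[C@@H]1CC(=O)Oc2cc(O)cc(O)c12 | intermediate
5 | tigloyl chloride, (2E)-2-methylbut-2-enoyl chloride | C/C=C(\C)C(Cl)=O | starting material
6 | (4R)-5,7-dihydroxy-8-[(2E)-2-methylbut-2-enoyl]-4-propyl-3,4-dihydro-2H-chromen-2-one | CCC[C@@H]1CC(=O)Oc2c(C(=O)/C(C)=C/C)c(O)cc(O)c12 | intermediate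
7 | acetic anhydride | CC(=O)OC(C)=O | starting material
8 | (4R)-7-hydroxy-8-[(2E)-2-methylbut-2-enoyl]-2-oxo-4-propyl-3,4-dihydro-2H-chromen-5-yl acetate | CCC[C@@H]1CC(=O)Oc2c(C(=O)/C(C)=C/C)c(O)cc(OC(C)=O)c12 | intermediate
9 | 2-methylbut-3-en-2-ol | CC(C)(O)C=C | starting material
10 | di-tert-butyl dicarbonate | CC(C)(C)OC(=O)OC(=O)OC(C)(C)C | starting material
11 | tert-butyl 2-methylbut-3-en-2-yl carbonate | CC(C)(C)OC(=O)OC(C)(C)C=C | intermediate
12 | (4R)-8-[(2E)-2-methylbut-2-enoyl]-7-[(2-methylbut-3-en-2-yl)oxy]-2-oxo-4-propyl-3,4-dihydro-2H-chromen-5-yl acetate | CCC[C@@H]1CC(=O)Oc2c(C(=O)/C(C)=C/C)c(OC(C)(C)C=C)cc(OC(C)=O)c12 | intermediate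
13 | methanol | CO | starting material
14 | deacetylated lactone, (4R)-5-hydroxy-8-[(2E)-2-methylbut-2-enoyl]-7-[(2-methylbut-3-en-2-yl)oxy]-4-propyl-3,4-dihydro-2H-chromen-2-one (formed in step 7, not isolated) | CCC[C@@H]1CC(=O)Oc2c(C(=O)/C(C)=C/C)c(OC(C)(C)C=C)cc(O)c12 | intermediate
15 | seco phenol ester, methyl (3R)-3-{2,6-dihydroxy-3-[(2E)-2-methylbut-2-enoyl]-4-[(2-methylbut-3-en-2-yl)oxy]phenyl}hexanoate (formed in step 7, not isolated) | CCC[C@H](CC(=O)OC)c1c(O)cc(OC(C)(C)C=C)c(C(=O)/C(C)=C/C)c1O | intermediate
16 | methyl (3R)-3-{(2R,3S)-7-hydroxy-2,3-dimethyl-5-[(2-methylbut-3-en-2-yl)oxy]-4-oxo-3,4-dihydro-2H-chromen-8-yl}hexanoate | CCC[C@H](CC(=O)OC)c1c(O)cc(OC(C)(C)C=C)c2c1O[C@H](C)[C@H](C)C2=O | intermediate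
17 | methyl (3R)-3-[(2R,3S)-5,7-dihydroxy-2,3-dimethyl-6-(3-methylbut-2-en-1-yl)-4-oxo-3,4-dihydro-2H-chromen-8-yl]hexanoate | CCC[C@H](CC(=O)OC)c1c(O)c(CC=C(C)C)c(O)c2c1O[C@H](C)[C@H](C)C2=O | target

**Step count and risks**
Total step count: 8. Longest linear sequence: 7 steps (steps 1–4 and 6–8; step 5 prepares reagent 11).

Step 7 (the proposed new method). What may go wrong: slow or incomplete alkaloid-mediated opening of the lactone, or loss of enantio- and cis-selectivity of the ring closure in the methanol-containing medium. The fallback sets out from 12 and returns at 16, and it separates the ester cleavage from the ring closure. Neutral tin-catalysed transesterification (1,3-dichloro-1,1,3,3-tetrabutyldistannoxane, (ClBu2Sn)2O, 5 mol%, MeOH–toluene, 45 °C) should cleave acetate and lactone without generating a phenoxide, so that seco phenol ester 15 can be isolated. Compound 15 is then cyclised under the known aprotic conditions (quinine 10 mol%, PhCl, rt) to 16. No compound outside the list arises (F0).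

Step 6. What may go wrong: slow O-alkylation of the hydrogen-bonded phenol by the bulky tertiary allyl electrophile, drift to the linear ether by re-ionisation, or premature conjugate addition of O7 to the enone. The fallback sets out from 6 and returns at 17; the two oxygens exchange roles, so that no carbon electrophile has to attack the chelated hydroxyl. Palladium allylation of 6 with 11 (1.1 equiv, Pd(PPh3)4, THF, 0 °C) should go to the free 5-hydroxyl only and give the 5-(2-methylbut-3-en-2-yl) ether F1. The chelated 7-hydroxyl is then silylated with i-Pr3SiOSO2CF3 and 2,6-lutidine (CH2Cl2, −78 °C) to the silyl ether F2. The quinine/methanol ring opening and ring closure of step 7 (or its stepwise form) passes through the seco phenol F3 to the chromanone F4, which now carries the silyl group on O5 and the allyl ether on O7. Claisen shift from O7 (toluene, 100 °C), for which C6 is again the only open ortho carbon, gives the 6-prenyl phenol F5. Bu4NF buffered with AcOH (THF, 0 °C) removes the silyl group and gives 17.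

Step 3. What may go wrong: acylation at the other free ring carbon (poor regioselectivity), or Lewis-acid-induced cyclisation onto the new enone. The fallback sets out from 4 and returns at 17. If acylation prefers C6, the product is the 6-tigloyl isomer F6, the other lactone of the same seco acid, and it is carried on in a different order with the lactone kept as the protecting ring for the target's O7. F6 is used at once, because its enone has two free ortho hydroxyls. Palladium allylation with 11 (Pd(PPh3)4, THF, 0 °C) should go to the open 7-hydroxyl and not to the 5-hydroxyl, which is crowded by the propyl-bearing C4, and give the 7-ether F7. Quinine (10 mol%, PhCl, rt) then closes the pyranone ring from the only free hydroxyl, on C5, onto the enone to give the tricyclic lactone F8. Claisen shift (Eu(fod)3, CHCl3, 60 °C) moves the allyl group to C8 of the lactone skeleton and gives the phenol F9. Neutral methanolysis ((ClBu2Sn)2O cat., MeOH–toluene, 45 °C) opens the lactone to 17.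

**Further compounds**
F0 | step 7 | none | none
F1 | step 6 | (4R)-7-hydroxy-8-[(2E)-2-methylbut-2-enoyl]-5-[(2-methylbut-3-en-2-yl)oxy]-4-propyl-3,4-dihydro-2H-chromen-2-one | CCC[C@@H]1CC(=O)Oc2c(C(=O)/C(C)=C/C)c(O)cc(OC(C)(C)C=C)c12
F2 | step 6 | (4R)-8-[(2E)-2-methylbut-2-enoyl]-5-[(2-methylbut-3-en-2-yl)oxy]-4-propyl-7-{[tri(propan-2-yl)silyl]oxy}-3,4-dihydro-2H-chromen-2-one | CCC[C@@H]1CC(=O)Oc2c(C(=O)/C(C)=C/C)c(O[Si](C(C)C)(C(C)C)C(C)C)cc(OC(C)(C)C=C)c12
F3 | step 6 | methyl (3R)-3-{2-hydroxy-3-[(2E)-2-methylbut-2-enoyl]-6-[(2-methylbut-3-en-2-yl)oxy]-4-{[tri(propan-2-yl)silyl]oxy}phenyl}hexanoate (not isolated) | CCC[C@H](CC(=O)OC)c1c(OC(C)(C)C=C)cc(O[Si](C(C)C)(C(C)C)C(C)C)c(C(=O)/C(C)=C/C)c1O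
F4 | step 6 | methyl (3R)-3-{(2R,3S)-2,3-dimethyl-7-[(2-methylbut-3-en-2-yl)oxy]-4-oxo-5-{[tri(propan-2-yl)silyl]oxy}-3,4-dihydro-2H-chromen-8-yl}hexanoate | CCC[C@H](CC(=O)OC)c1c(OC(C)(C)C=C)cc(O[Si](C(C)C)(C(C)C)C(C)C)c2c1O[C@H](C)[C@H](C)C2=O
F5 | step 6 | methyl (3R)-3-{(2R,3S)-7-hydroxy-2,3-dimethyl-6-(3-methylbut-2-en-1-yl)-4-oxo-5-{[tri(propan-2-yl)silyl]oxy}-3,4-dihydro-2H-chromen-8-yl}hexanoate | CCC[C@H](CC(=O)OC)c1c(O)c(CC=C(C)C)c(O[Si](C(C)C)(C(C)C)C(C)C)c2c1O[C@H](C)[C@H](C)C2=O
F6 | step 3 | (4R)-5,7-dihydroxy-6-[(2E)-2-methylbut-2-enoyl]-4-propyl-3,4-dihydro-2H-chromen-2-one | CCC[C@@H]1CC(=O)Oc2cc(O)c(C(=O)/C(C)=C/C)c(O)c12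
F7 | step 3 | (4R)-5-hydroxy-6-[(2E)-2-methylbut-2-enoyl]-7-[(2-methylbut-3-en-2-yl)oxy]-4-propyl-3,4-dihydro-2H-chromen-2-one | CCC[C@@H]1CC(=O)Oc2cc(OC(C)(C)C=C)c(C(=O)/C(C)=C/C)c(O)c12
F8 | step 3 | tricyclic lactone: (4R)-4-propylchroman-2-one bearing, fused across its C5 oxygen and C6, the (2R,3S)-2,3-dimethyl-4-oxopyran ring (ring oxygen on C5, carbonyl carbon on C6), and the 7-[(2-methylbut-3-en-2-yl)oxy] group | CCC[C@@H]1CC(=O)Oc2cc(OC(C)(C)C=C)c3c(c12)O[C@H](C)[C@H](C)C3=O
F9 | step 3 | the same tricyclic lactone after the Claisen shift: 7-hydroxyl free, 3-methylbut-2-en-1-yl group on C8 of the lactone skeleton | CCC[C@@H]1CC(=O)Oc2c(CC=C(C)C)c(O)c3c(c12)O[C@H](C)[C@H](C)C3=O
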